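## Retrosynthetic overview
- The sulfate goes on last. Scolopendrine comes from the free 8-phenol with the 4'-OH masked as a benzyl ether (O-sulfation, then hydrogenolysis).
- Both C–C bonds of the CH2 bridge (C7–CH2 and CH2–aryl) are cut together. This gives 8-hydroxy-3-methoxyquinolin-2(1H)-one, formaldehyde and [4-(benzyloxy)-3-methoxyphenyl]boronic acid, joined in the new three-component step.
- Ring B (the pyridone) is cut at C3–C4 (glycolate aldol) and N1–C2 (reductive lactamisation). This leads back to 3-hydroxy-2-nitrobenzaldehyde and methyl methoxyacetate.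
- Ring order: both benzene rings (ring A of the quinolinone, ring C of the vanillyl unit) are bought. Ring B is the only permanent ring made (step 3). A transient dioxaborinine ring is made and opened in step 4.

Assumption: the target SMILES has no stereocentre and no stereogenic double bond, so it is achiral and needs no enantiocontrol; it is delivered as the free hydrogen sulfate exactly as drawn.

## Route

Step 1
Reactants: 1 3-hydroxy-2-nitrobenzaldehyde
Product: 2 3-(benzyloxy)-2-nitrobenzaldehyde
Conditions: BnBr (1.1 equiv), K2CO3 (1.5 equiv), DMF, rt, 6 h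
Reagents that add atoms: benzyl bromide, BrCc1ccccc1
Why: Williamson ether synthesis: the acidic ortho-nitrophenol is fully ionised by K2CO3 and O-benzylated cleanly, while the aldehyde and nitro group are inert.

Step 2
Reactants: 2 3-(benzyloxy)-2-nitrobenzaldehyde; 3 methyl methoxyacetate
Product: 6 methyl 3-[3-(benzyloxy)-2-nitrophenyl]-3-hydroxy-2-methoxypropanoate (racemic syn/anti mixture), via lithium enolate 4 (not isolated), via lithium aldolate 5 (not isolated)
Conditions: 3 (1.3 equiv), LiN(iPr)2 (1.25 equiv), THF, −78 °C, 30 min; add 2, −78 °C, 1 h; AcOH (1.5 equiv), −78 °C to rt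
Reagents that add atoms: none
Why: Directed glycolate aldol addition: the preformed lithium ester enolate adds to the non-enolisable, strongly electrophilic aldehyde at −78 °C and the cold AcOH quench prevents retro-aldol; the two new stereocentres form as a racemic syn/anti mixture, which does not matter because both become sp2 in step 3.

Step 3
Reactants: 6 methyl 3-[3-(benzyloxy)-2-nitrophenyl]-3-hydroxy-2-methoxypropanoate
Product: 9 8-hydroxy-3-methoxyquinolin-2(1H)-one, via aminophenol ester 7 (not isolated), via dihydroxylactam 8 (not isolated)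
Conditions: H2 (1 atm), 10% Pd/C, MeOH, rt, 8 h; filter, evaporate; AcOH, p-toluenesulfonic acid monohydrate (10 mol %), 100 °C, 3 h
Reagents that add atoms: none
Why: Reductive cyclisation: catalytic hydrogenation turns NO2 into NH2 and cleaves the benzyl ether, the aniline closes ring B by 6-exo-trig lactamisation on the methyl ester, and acid-catalysed E1 dehydration of the benzylic alcohol is driven by aromatisation to the 2-quinolone, which erases both stereocentres.

Step 4
Reactants: 9 8-hydroxy-3-methoxyquinolin-2(1H)-one; 10 [4-(benzyloxy)-3-methoxyphenyl]boronic acid; 11 paraformaldehyde (source of CH2O)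
Product: 14 7-[4-(benzyloxy)-3-methoxybenzyl]-8-hydroxy-3-methoxyquinolin-2(1H)-one, via dioxaborinine 12 (not isolated), via aryl metaborate 13 (not isolated)
Conditions: 10 (1.1 equiv), 11 (2 equiv CH2O), EtCO2H (30 mol %), PhMe–1,4-dioxane 3:1, Dean–Stark, 110 °C, 16 h; evaporate; (CF3SO2)2NH (10 mol %), ClCH2CH2Cl–(CF3)2CHOH 4:1 (0.02 M), 40 °C, 4 h; H2O work-up
Reagents that add atoms: none
Why: Proposed new method: the boronic acid acts as both ortho-directing template and aryl donor – 10 esterifies the 8-OH, delivers formaldehyde to C7 through the six-membered Nagata-type transition state (B, O8, C8, C7, CH2, O) and closes to dioxaborinine 12, so the intrinsically more reactive C5 is bypassed and no free phenol remains; catalytic (CF3SO2)2NH in ionising (CF3)2CHOH then cleaves the benzylic C–O bond to a boron-bound ortho-quinone methide (stabilised by O8 and, vinylogously through C4a–C4–C3, by the 3-OMe), whose CH2 terminus is attacked by the ipso carbon of the B-aryl group (para to OBn) through a six-membered array, a 1,5 boron-to-carbon aryl shift that isomerises 12 to metaborate 13 with high dilution favouring the intramolecular ipso path, and water then gives 14; the closest known reaction types are the phenylboronic-acid-templated ortho-hydroxyalkylation of phenols (where the B-phenyl never migrates), the Petasis borono-Mannich reaction and the addition of aryl boronates to ortho-quinone methides, including phenol/aldehyde/boronate condensations of very electron-rich phenols, but a formaldehyde-based ortho-C–H benzylation in which the template aryl itself migrates, on a hydroxycarbostyril, has not been shown.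

Step 5
Reactants: 14 7-[4-(benzyloxy)-3-methoxybenzyl]-8-hydroxy-3-methoxyquinolin-2(1H)-one
Product: 16 sodium 7-[4-(benzyloxy)-3-methoxybenzyl]-3-methoxy-2-oxo-1,2-dihydroquinolin-8-yl sulfate, via pyridinium sulfate 15 (not isolated)
Conditions: SO3·pyridine (4 equiv), pyridine, 50 °C, 12 h; aq. NaHCO3, 0 °C; C18 chromatography (H2O–MeOH)
Reagents that add atoms: SO3·pyridine, O=S(=O)([O-])[n+]1ccccc1; NaHCO3, [Na+].OC([O-])=O
Why: Phenol O-sulfation with an amine–SO3 complex: the 8-OH is the only free hydroxyl (the 4'-OH is a benzyl ether and the lactam gives no sulfamate that survives aqueous base), and the NaHCO3 work-up fixes the product as its base-stable sodium salt.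

Step 6
Reactants: 16 sodium 7-[4-(benzyloxy)-3-methoxybenzyl]-3-methoxy-2-oxo-1,2-dihydroquinolin-8-yl sulfate
Product: 18 scolopendrine, via scolopendrine sodium salt 17 (not isolated)
Conditions: H2 (1 atm), 10% Pd/C, MeOH–H2O 9:1, rt, 4 h; filter; 1.0 M HCl (1.0 equiv), 0 °C; C18 desalting (H2O, then MeOH), lyophilise
Reagents that add atoms: none
Why: Benzyl ether hydrogenolysis: aryl sulfate monoester salts, the diarylmethane and the aromatic 2-quinolone are inert to H2 over Pd/C at 1 atm, and one equivalent of cold HCl followed by reversed-phase desalting gives the free hydrogen sulfate before hydrolysis can set in.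

## Compound list
1 | 3-hydroxy-2-nitrobenzaldehyde | O=Cc1cccc(O)c1[N+](=O)[O-] | starting material
2 | 3-(benzyloxy)-2-nitrobenzaldehyde | O=Cc1cccc(OCc2ccccc2)c1[N+](=O)[O-] | intermediate
3 | methyl methoxyacetate | COCC(=O)OC | starting material
4 | lithium enolate of 3 (not isolated, geometry undefined) | COC=C([O-])OC.[Li+] | intermediate
5 | lithium aldolate of 6 (not isolated, diastereomer mixture) | COC(=O)C(OC)C([O-])c1cccc(OCc2ccccc2)c1[N+](=O)[O-].[Li+] | intermediate
6 | methyl 3-[3-(benzyloxy)-2-nitrophenyl]-3-hydroxy-2-methoxypropanoate (racemic syn/anti mixture, no defined stereocentre) | COC(=O)C(OC)C(O)c1cccc(OCc2ccccc2)c1[N+](=O)[O-] | intermediate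
7 | methyl 3-(2-amino-3-hydroxyphenyl)-3-hydroxy-2-methoxypropanoate (not isolated, diastereomer mixture) | COC(=O)C(OC)C(O)c1cccc(O)c1N | intermediate
8 | 4,8-dihydroxy-3-methoxy-3,4-dihydroquinolin-2(1H)-one (not isolated, diastereomer mixture) | COC1C(O)c2cccc(O)c2NC1=O | intermediate
9 | 8-hydroxy-3-methoxyquinolin-2(1H)-one | COc1cc2cccc(O)c2[nH]c1=O | intermediate
10 | [4-(benzyloxy)-3-methoxyphenyl]boronic acid | COc1cc(B(O)O)ccc1OCc1ccccc1 | starting material
11 | paraformaldehyde (counted as CH2O) | C=O | starting material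
12 | 2-[4-(benzyloxy)-3-methoxyphenyl]-8-methoxy-4H-[1,3,2]dioxaborinino[5,4-h]quinolin-9(10H)-one (ring C7–CH2–O–B(aryl)–O–C8 fused on the quinolinone; not isolated) | COc1cc2ccc3COB(c4ccc(OCc5ccccc5)c(OC)c4)Oc3c2[nH]c1=O | intermediate
13 | 7-[4-(benzyloxy)-3-methoxybenzyl]-3-methoxy-2-oxo-1,2-dihydroquinolin-8-yl metaborate (drawn as the monomer; not isolated) | COc1cc2ccc(Cc3ccc(OCc4ccccc4)c(OC)c3)c(OB=O)c2[nH]c1=O | intermediate
14 | 7-[4-(benzyloxy)-3-methoxybenzyl]-8-hydroxy-3-methoxyquinolin-2(1H)-one | COc1cc2ccc(Cc3ccc(OCc4ccccc4)c(OC)c3)c(O)c2[nH]c1=O | intermediate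
15 | pyridinium 7-[4-(benzyloxy)-3-methoxybenzyl]-3-methoxy-2-oxo-1,2-dihydroquinolin-8-yl sulfate (not isolated) | COc1cc2ccc(Cc3ccc(OCc4ccccc4)c(OC)c3)c(OS(=O)(=O)[O-])c2[nH]c1=O.c1cc[nH+]cc1 | intermediate
16 | sodium 7-[4-(benzyloxy)-3-methoxybenzyl]-3-methoxy-2-oxo-1,2-dihydroquinolin-8-yl sulfate | COc1cc2ccc(Cc3ccc(OCc4ccccc4)c(OC)c3)c(OS(=O)(=O)[O-])c2[nH]c1=O.[Na+] | intermediate
17 | sodium 7-(4-hydroxy-3-methoxybenzyl)-3-methoxy-2-oxo-1,2-dihydroquinolin-8-yl sulfate (not isolated) | COc1cc2ccc(Cc3ccc(O)c(OC)c3)c(OS(=O)(=O)[O-])c2[nH]c1=O.[Na+] | intermediate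
18 | scolopendrine, 7-(4-hydroxy-3-methoxybenzyl)-3-methoxy-2-oxo-1,2-dihydroquinolin-8-yl hydrogen sulfate (achiral) | COc1cc(Cc2ccc3cc(OC)c(=O)[nH]c3c2OS(=O)(=O)O)ccc1O | target

## Step count and risk
Total step count: 6. Longest linear sequence: 6 steps (1 to 18).

**Step 4 (the proposed new step).**
- Risks are a reversible N1,O8-methylene acetal as an off-cycle species and protodeboronation of 10.
- Attack at C6' of the B-aryl ring instead of the ipso carbon, and oligomerisation of the quinone methide, are further risks.
- The fallback is known chemistry: ortho-specific phenol alkylation through a phenylboronic acid template, followed by ionic hydrogenation. The aryl group comes in with the aldehyde instead of from boron.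
- It sets out from 9. Treating 9 with PhB(OH)2, 4-(benzyloxy)-3-methoxybenzaldehyde and catalytic Cl3CCO2H in PhMe–1,4-dioxane under Dean–Stark conditions gives racemic 4-[4-(benzyloxy)-3-methoxyphenyl]-8-methoxy-2-phenyl-4H-[1,3,2]dioxaborinino[5,4-h]quinolin-9(10H)-one F1.
- Et3SiH and CF3CO2H in CH2Cl2 at 0 °C then reduce its doubly benzylic C–O bond, and aqueous work-up frees the phenol. The fallback comes back to the route at 14.

**Step 3 (hydrogenation, lactamisation and dehydration cascade).**
- Risks are arrest at the N-hydroxylactam, hydrogenolysis of the benzylic C4–OH, and air oxidation of the aminophenol.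
- The fallback reverses the order of bond formation in ring B (N1–C2 first, then C3–C4) and never carries a benzylic alcohol through a hydrogenation. It sets out from 2 and so also bypasses step 2.
- H2 over sulfided 5% Pt/C in EtOAc gives 2-amino-3-(benzyloxy)benzaldehyde F2.
- Methoxyacetyl chloride and pyridine in CH2Cl2 give N-[2-(benzyloxy)-6-formylphenyl]-2-methoxyacetamide F3.
- KOtBu in THF (Camps-type intramolecular aldol condensation) gives 8-(benzyloxy)-3-methoxyquinolin-2(1H)-one F4.
- H2 over 10% Pd/C in MeOH cleaves the benzyl ether. The fallback comes back to the route at 9.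

**Step 5 (sulfation of the doubly flanked 8-OH and handling of the polar salt).**
- The fallback replaces direct SO3 transfer by a protected sulfate diester that is neutral and can be chromatographed on silica. It sets out from 14.
- 2,2,2-Trichloroethyl chlorosulfate, Et3N and 4-(dimethylamino)pyridine in THF give 7-[4-(benzyloxy)-3-methoxybenzyl]-3-methoxy-2-oxo-1,2-dihydroquinolin-8-yl 2,2,2-trichloroethyl sulfate F5.
- Zn dust and HCO2NH4 in MeOH at rt remove the trichloroethyl group by reductive fragmentation. This gives ammonium 7-[4-(benzyloxy)-3-methoxybenzyl]-3-methoxy-2-oxo-1,2-dihydroquinolin-8-yl sulfate F6.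
- Evaporation with NaHCO3 (1 equiv) exchanges the cation. The fallback comes back to the route at 16.

## Further compounds
F1 | step 4 | 4-[4-(benzyloxy)-3-methoxyphenyl]-8-methoxy-2-phenyl-4H-[1,3,2]dioxaborinino[5,4-h]quinolin-9(10H)-one (racemic) | COc1cc2ccc3C(c4ccc(OCc5ccccc5)c(OC)c4)OB(c4ccccc4)Oc3c2[nH]c1=O
F2 | step 3 | 2-amino-3-(benzyloxy)benzaldehyde | Nc1c(C=O)cccc1OCc1ccccc1
F3 | step 3 | N-[2-(benzyloxy)-6-formylphenyl]-2-methoxyacetamide | COCC(=O)Nc1c(C=O)cccc1OCc1ccccc1
F4 | step 3 | 8-(benzyloxy)-3-methoxyquinolin-2(1H)-one | COc1cc2cccc(OCc3ccccc3)c2[nH]c1=O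
F5 | step 5 | 7-[4-(benzyloxy)-3-methoxybenzyl]-3-methoxy-2-oxo-1,2-dihydroquinolin-8-yl 2,2,2-trichloroethyl sulfate | COc1cc2ccc(Cc3ccc(OCc4ccccc4)c(OC)c3)c(OS(=O)(=O)OCC(Cl)(Cl)Cl)c2[nH]c1=O
F6 | step 5 | ammonium 7-[4-(benzyloxy)-3-methoxybenzyl]-3-methoxy-2-oxo-1,2-dihydroquinolin-8-yl sulfate | COc1cc2ccc(Cc3ccc(OCc4ccccc4)c(OC)c3)c(OS(=O)(=O)[O-])c2[nH]c1=O.[NH4+]
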